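**Retrosynthetic overview**

- The target is a 2,3,5,6-tetramethoxy-1,4-phenylene core (ring C) carrying a 6-methoxyindol-3-yl unit (ring A) and a 5-hydroxyindol-3-yl unit (ring B). The last step only strips two N-trifluoroacetyl groups and one pivalate.
- Key disconnection: both indole C3–C3a bonds. Each indole C3 (the carbon bonded to ring C) is the carbonyl carbon of an aryl ketone on 1,4-diacylated ring C, and each C3a is the ortho carbon of an N-trifluoroacetyl anilide whose nitrogen sits on the ketone's α-CH2. A double acid cyclodehydration closes both pyrrole rings, ring A first and ring B second.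
- The bis(anilinoacetyl)arene is cut at its two N–CH2 bonds into 3-methoxyaniline, 4-aminophenyl pivalate and ring C carrying two haloacetyl handles.
- The two handles are made non-equivalent and are installed one after the other: a chloroacetyl group by mono Br/Li exchange of the dibromide and Weinreb acylation, then a bromoacetyl group from the remaining C–Br by Stille coupling and NBS/H2O. Two identical haloacetyl groups would allow only a statistical monoamination, made worse by N,N-dialkylation when the electrophile is in excess.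

Key step: step 11

Remark on the chemistry: 2-chloro-N-methoxy-N-methylacetamide is taken as a purchased building block in addition to the four obvious starting materials.

**Route**

Step 1
Reactants: 1 1,2,4,5-tetramethoxybenzene
Product: 2 1,4-dibromo-2,3,5,6-tetramethoxybenzene
Conditions: Br2 (2.2 equiv), CH2Cl2, 0 °C to rt
Reagents that add atoms: bromine, BrBr
Why: Twofold electrophilic aromatic bromination, in which the only two free positions of 1 are each flanked by two methoxy groups, so both are substituted and no isomer can form.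

Step 2
Reactants: 2 1,4-dibromo-2,3,5,6-tetramethoxybenzene; 3 2-chloro-N-methoxy-N-methylacetamide
Product: 5 1-(4-bromo-2,3,5,6-tetramethoxyphenyl)-2-chloroethan-1-one, via (4-bromo-2,3,5,6-tetramethoxyphenyl)lithium 4 (not isolated)
Conditions: n-BuLi (1.0 equiv), THF, −78 °C; then 3, −78 to 0 °C; aq NH4Cl
Reagents that add atoms: none
Why: Bromine–lithium exchange with one equivalent of n-BuLi at −78 °C should stop at the monolithio stage, and the aryllithium adds once to the amide because the chelated tetrahedral adduct persists until work-up (Weinreb ketone synthesis), which gives the chloromethyl ketone directly and leaves the second C–Br as a distinct handle.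

Step 3
Reactants: 5 1-(4-bromo-2,3,5,6-tetramethoxyphenyl)-2-chloroethan-1-one; 6 3-methoxyaniline
Product: 8 1-(4-bromo-2,3,5,6-tetramethoxyphenyl)-2-[(3-methoxyphenyl)amino]ethan-1-one, via 1-(4-bromo-2,3,5,6-tetramethoxyphenyl)-2-iodoethan-1-one 7 (not isolated)
Conditions: 6 (2.5 equiv), NaI (0.2 equiv), NaHCO3, MeCN, 60 °C
Reagents that add atoms: none
Why: SN2 N-alkylation of the aniline by the α-haloketone, accelerated by Finkelstein exchange to the iodoketone, in which the excess aniline and the low nucleophilicity of the N-aryl α-aminoketone should hold the reaction at monoalkylation while the twisted di-ortho-substituted ketone does not form an imine.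

Step 4
Reactants: 8 1-(4-bromo-2,3,5,6-tetramethoxyphenyl)-2-[(3-methoxyphenyl)amino]ethan-1-one
Product: 9 N-[2-(4-bromo-2,3,5,6-tetramethoxyphenyl)-2-oxoethyl]-2,2,2-trifluoro-N-(3-methoxyphenyl)acetamide
Conditions: (CF3CO)2O (1.5 equiv), pyridine, CH2Cl2, 0 °C
Reagents that add atoms: trifluoroacetic anhydride, O=C(OC(=O)C(F)(F)F)C(F)(F)F
Why: N-acylation of the secondary arylamine, which protects the nitrogen and its ring against NBS in step 6 and installs the acyl group that the Bischler closure needs.

Step 5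
Reactants: 9 N-[2-(4-bromo-2,3,5,6-tetramethoxyphenyl)-2-oxoethyl]-2,2,2-trifluoro-N-(3-methoxyphenyl)acetamide; 10 tributyl(1-ethoxyvinyl)stannane
Product: 11 N-{2-[4-(1-ethoxyvinyl)-2,3,5,6-tetramethoxyphenyl]-2-oxoethyl}-2,2,2-trifluoro-N-(3-methoxyphenyl)acetamide
Conditions: 10 (1.5 equiv), Pd(PPh3)4 (5 mol %), toluene, 110 °C; crude product through Et3N-deactivated silica
Reagents that add atoms: none
Why: Stille coupling at zerovalent palladium (oxidative addition into the aryl C–Br bond, transfer of the 1-ethoxyvinyl group from tin, reductive elimination) under neutral, base-free conditions that leave the ketone, its acidic α-CH2 and the trifluoroacetamide untouched, with the para acyl group helping oxidative addition at the di-ortho-methoxy bromide.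

Step 6
Reactants: 11 N-{2-[4-(1-ethoxyvinyl)-2,3,5,6-tetramethoxyphenyl]-2-oxoethyl}-2,2,2-trifluoro-N-(3-methoxyphenyl)acetamide
Product: 12 N-{2-[4-(bromoacetyl)-2,3,5,6-tetramethoxyphenyl]-2-oxoethyl}-2,2,2-trifluoro-N-(3-methoxyphenyl)acetamide
Conditions: NBS (1.05 equiv), THF/H2O (4:1), 0 °C
Reagents that add atoms: N-bromosuccinimide, O=C1CCC(=O)N1Br; water, O
Why: Electrophilic bromination of the enol ether gives an α-bromo oxocarbenium ion that water captures, and the hemiketal loses ethanol to give the bromomethyl ketone; the enol ether should react far faster than the N-acylated anisole ring, so one equivalent of NBS at 0 °C is selective.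

Step 7
Reactants: 13 4-nitrophenol
Product: 14 4-nitrophenyl 2,2-dimethylpropanoate (4-nitrophenyl pivalate)
Conditions: t-BuCOCl (1.2 equiv), Et3N, DMAP (cat.), CH2Cl2, 0 °C to rt
Reagents that add atoms: pivaloyl chloride, CC(C)(C)C(=O)Cl
Why: O-acylation of the phenol with nucleophilic catalysis by DMAP; the pivalate is chosen because it is stable in CF3CO2H and too hindered for acyl transfer to the aniline made in step 8.

Step 8
Reactants: 14 4-nitrophenyl 2,2-dimethylpropanoate
Product: 15 4-aminophenyl 2,2-dimethylpropanoate (4-aminophenyl pivalate)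
Conditions: H2 (1 atm), Pd/C (10 %), EtOAc, rt; used promptly
Reagents that add atoms: none
Why: Catalytic hydrogenation of the nitro group over Pd/C under neutral conditions leaves the aryl ester intact.

Step 9
Reactants: 12 N-{2-[4-(bromoacetyl)-2,3,5,6-tetramethoxyphenyl]-2-oxoethyl}-2,2,2-trifluoro-N-(3-methoxyphenyl)acetamide; 15 4-aminophenyl 2,2-dimethylpropanoate
Product: 16 4-{[2-(2,3,5,6-tetramethoxy-4-{[(3-methoxyphenyl)(trifluoroacetyl)amino]acetyl}phenyl)-2-oxoethyl]amino}phenyl 2,2-dimethylpropanoate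
Conditions: 15 (1.5 equiv), NaHCO3, MeCN, rt to 40 °C
Reagents that add atoms: none
Why: SN2 N-alkylation of the primary arylamine by the bromomethyl ketone, in which the excess of 15 limits dialkylation and bicarbonate is too weak to cleave the trifluoroacetamide or the pivalate.

Step 10
Reactants: 16 4-{[2-(2,3,5,6-tetramethoxy-4-{[(3-methoxyphenyl)(trifluoroacetyl)amino]acetyl}phenyl)-2-oxoethyl]amino}phenyl 2,2-dimethylpropanoate
Product: 17 4-{[2-(2,3,5,6-tetramethoxy-4-{[(3-methoxyphenyl)(trifluoroacetyl)amino]acetyl}phenyl)-2-oxoethyl](trifluoroacetyl)amino}phenyl 2,2-dimethylpropanoate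
Conditions: (CF3CO)2O (1.5 equiv), pyridine, CH2Cl2, 0 °C
Reagents that add atoms: trifluoroacetic anhydride, O=C(OC(=O)C(F)(F)F)C(F)(F)F
Why: N-acylation of the remaining secondary arylamine completes the bis(N-aryl-N-trifluoroacetylaminoacetyl)arene with both nitrogens blocked against exchange.

Step 11
Reactants: 17 4-{[2-(2,3,5,6-tetramethoxy-4-{[(3-methoxyphenyl)(trifluoroacetyl)amino]acetyl}phenyl)-2-oxoethyl](trifluoroacetyl)amino}phenyl 2,2-dimethylpropanoate
Product: 19 3-{2,3,5,6-tetramethoxy-4-[6-methoxy-1-(trifluoroacetyl)-1H-indol-3-yl]phenyl}-1-(trifluoroacetyl)-1H-indol-5-yl 2,2-dimethylpropanoate, via mono-cyclised ring A indole ketone 18 (not isolated)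
Conditions: CF3CO2H/(CF3CO)2O (10:1), 0.02 M, rt, then 70 °C; crude product taken on
Reagents that add atoms: none
Why: In CF3CO2H each aryl ketone, held out of conjugation with ring C by its two ortho methoxy groups, is protonated and attacked by the ortho carbon of the anilide ring tethered through N–CH2 (intramolecular Friedel–Crafts hydroxyalkylation), and the tertiary benzylic 3-hydroxyindoline loses water, taken up by (CF3CO)2O, to give the N-trifluoroacetylindole. This is the Bischler indole synthesis in its N-acyl variant, the acid cyclodehydration of N-acyl α-anilino ketones to 3-substituted indoles. Each closure is a 5-exo-trig attack on the carbonyl carbon that forms a C3–C3a bond and one pyrrole ring; ring A should close first at room temperature through 18 because its attacking carbon is para to the methoxy group, and ring B should close on heating at a carbon ortho to the amide nitrogen and meta to the pivalate. No stereocentre is formed. Two selectivities are needed: the 3-methoxyanilide must react at the carbon para to OMe and not at the carbon between N and OMe, which the crowding of that position and the peri clash of a 4-methoxy group with the bulky aryl on C3 should secure, and the 3-aryl pattern must not rearrange to 2-aryl, which the N-trifluoroacetyl groups secure by preventing aniline exchange at the ketone, while the 4-substituted anilide has two equivalent ortho carbons. The pivalate and the aryl methyl ethers are stable to CF3CO2H, and the poorly nucleophilic trifluoroacetamide oxygen does not compete for the protonated ketone.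

Step 12
Reactants: 19 3-{2,3,5,6-tetramethoxy-4-[6-methoxy-1-(trifluoroacetyl)-1H-indol-3-yl]phenyl}-1-(trifluoroacetyl)-1H-indol-5-yl 2,2-dimethylpropanoate
Product: 20 3-[2,3,5,6-tetramethoxy-4-(6-methoxy-1H-indol-3-yl)phenyl]-1H-indol-5-ol (CNP0234672.0)
Conditions: K2CO3 (6 equiv), degassed MeOH/THF (3:1), argon, rt to 40 °C; aq NH4Cl
Reagents that add atoms: none
Why: Base-mediated methanolysis, in which the activated N-trifluoroacetyl amides on the indole nitrogens fall off at once and the aryl pivalate is transesterified on mild warming, run with exclusion of air because the 5-hydroxyindole phenoxide is prone to oxidation; the aryl methyl ethers are inert.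

**Compound list**

1 | 1,2,4,5-tetramethoxybenzene | COc1cc(OC)c(OC)cc1OC | starting material
2 | 1,4-dibromo-2,3,5,6-tetramethoxybenzene | COc1c(Br)c(OC)c(OC)c(Br)c1OC | intermediate
3 | 2-chloro-N-methoxy-N-methylacetamide | CON(C)C(=O)CCl | starting material
4 | (4-bromo-2,3,5,6-tetramethoxyphenyl)lithium | [Li]c1c(OC)c(OC)c(Br)c(OC)c1OC | intermediate
5 | 1-(4-bromo-2,3,5,6-tetramethoxyphenyl)-2-chloroethan-1-one | O=C(CCl)c1c(OC)c(OC)c(Br)c(OC)c1OC | intermediate
6 | 3-methoxyaniline | COc1cccc(N)c1 | starting material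
7 | 1-(4-bromo-2,3,5,6-tetramethoxyphenyl)-2-iodoethan-1-one | O=C(CI)c1c(OC)c(OC)c(Br)c(OC)c1OC | intermediate
8 | 1-(4-bromo-2,3,5,6-tetramethoxyphenyl)-2-[(3-methoxyphenyl)amino]ethan-1-one | COc1cccc(NCC(=O)c2c(OC)c(OC)c(Br)c(OC)c2OC)c1 | intermediate
9 | N-[2-(4-bromo-2,3,5,6-tetramethoxyphenyl)-2-oxoethyl]-2,2,2-trifluoro-N-(3-methoxyphenyl)acetamide | COc1cccc(N(CC(=O)c2c(OC)c(OC)c(Br)c(OC)c2OC)C(=O)C(F)(F)F)c1 | intermediate
10 | tributyl(1-ethoxyvinyl)stannane | C=C(OCC)[Sn](CCCC)(CCCC)CCCC | starting material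
11 | N-{2-[4-(1-ethoxyvinyl)-2,3,5,6-tetramethoxyphenyl]-2-oxoethyl}-2,2,2-trifluoro-N-(3-methoxyphenyl)acetamide | COc1cccc(N(CC(=O)c2c(OC)c(OC)c(C(=C)OCC)c(OC)c2OC)C(=O)C(F)(F)F)c1 | intermediate
12 | N-{2-[4-(bromoacetyl)-2,3,5,6-tetramethoxyphenyl]-2-oxoethyl}-2,2,2-trifluoro-N-(3-methoxyphenyl)acetamide | COc1cccc(N(CC(=O)c2c(OC)c(OC)c(C(=O)CBr)c(OC)c2OC)C(=O)C(F)(F)F)c1 | intermediate
13 | 4-nitrophenol | O=[N+]([O-])c1ccc(O)cc1 | starting material
14 | 4-nitrophenyl 2,2-dimethylpropanoate | CC(C)(C)C(=O)Oc1ccc([N+](=O)[O-])cc1 | intermediate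
15 | 4-aminophenyl 2,2-dimethylpropanoate | CC(C)(C)C(=O)Oc1ccc(N)cc1 | intermediate
16 | 4-{[2-(2,3,5,6-tetramethoxy-4-{[(3-methoxyphenyl)(trifluoroacetyl)amino]acetyl}phenyl)-2-oxoethyl]amino}phenyl 2,2-dimethylpropanoate | COc1cccc(N(CC(=O)c2c(OC)c(OC)c(C(=O)CNc3ccc(OC(=O)C(C)(C)C)cc3)c(OC)c2OC)C(=O)C(F)(F)F)c1 | intermediate
17 | 4-{[2-(2,3,5,6-tetramethoxy-4-{[(3-methoxyphenyl)(trifluoroacetyl)amino]acetyl}phenyl)-2-oxoethyl](trifluoroacetyl)amino}phenyl 2,2-dimethylpropanoate | COc1cccc(N(CC(=O)c2c(OC)c(OC)c(C(=O)CN(C(=O)C(F)(F)F)c3ccc(OC(=O)C(C)(C)C)cc3)c(OC)c2OC)C(=O)C(F)(F)F)c1 | intermediate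
18 | 4-[{2-[2,3,5,6-tetramethoxy-4-(6-methoxy-1-(trifluoroacetyl)-1H-indol-3-yl)phenyl]-2-oxoethyl}(trifluoroacetyl)amino]phenyl 2,2-dimethylpropanoate | COc1ccc2c(-c3c(OC)c(OC)c(C(=O)CN(C(=O)C(F)(F)F)c4ccc(OC(=O)C(C)(C)C)cc4)c(OC)c3OC)cn(C(=O)C(F)(F)F)c2c1 | intermediate
19 | 3-{2,3,5,6-tetramethoxy-4-[6-methoxy-1-(trifluoroacetyl)-1H-indol-3-yl]phenyl}-1-(trifluoroacetyl)-1H-indol-5-yl 2,2-dimethylpropanoate | COc1ccc2c(-c3c(OC)c(OC)c(-c4cn(C(=O)C(F)(F)F)c5ccc(OC(=O)C(C)(C)C)cc45)c(OC)c3OC)cn(C(=O)C(F)(F)F)c2c1 | intermediate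
20 | 3-[2,3,5,6-tetramethoxy-4-(6-methoxy-1H-indol-3-yl)phenyl]-1H-indol-5-ol | COc1ccc2c(-c3c(OC)c(OC)c(-c4c[nH]c5ccc(O)cc45)c(OC)c3OC)c[nH]c2c1 | target

**Step count and risk**

Total steps: 12. Longest linear sequence: 10 (steps 1–6 and 9–12); steps 7 and 8 form the side branch to 15.

Steps most likely to fail:

1. Step 11. The second closure may stall at the unactivated ortho carbon of the 4-pivaloyloxyanilide, and forcing the acid may cause ipso protonation and deacylation of the electron-rich ring C. The fallback keeps only the activated closure and brings ring B in preformed; it sets out from 9 and returns at 20. Compound 9 alone is cyclised in CF3CO2H at rt to 1-[3-(4-bromo-2,3,5,6-tetramethoxyphenyl)-6-methoxy-1H-indol-1-yl]-2,2,2-trifluoroethan-1-one F1. The coupling partner tert-butyl 5-(benzyloxy)-3-(4,4,5,5-tetramethyl-1,3,2-dioxaborolan-2-yl)-1H-indole-1-carboxylate F2 is made by C3-selective C–H borylation of purchased tert-butyl 5-(benzyloxy)-1H-indole-1-carboxylate with B2pin2, [Ir(OMe)(cod)]2 and 4,4'-di-tert-butyl-2,2'-bipyridine. Suzuki–Miyaura coupling of F1 with F2 (Pd(OAc)2, SPhos, K3PO4, toluene/H2O, 90 °C), in which the aqueous base also removes the labile N-trifluoroacetyl group, should give tert-butyl 5-(benzyloxy)-3-[2,3,5,6-tetramethoxy-4-(6-methoxy-1H-indol-3-yl)phenyl]-1H-indole-1-carboxylate F3. K2CO3 in refluxing MeOH cleaves the indole N-Boc group to give 5-(benzyloxy)-3-[2,3,5,6-tetramethoxy-4-(6-methoxy-1H-indol-3-yl)phenyl]-1H-indole F4, and hydrogenolysis (H2, Pd/C, EtOAc/MeOH) of the benzyl ether gives 20.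

2. Step 5. Oxidative addition at the doubly ortho-substituted, electron-rich C–Br bond may be slow, so that loss of the stannane and reduction of the bromide overtake coupling. The fallback avoids palladium and builds both arms by organolithium chemistry, accepting one statistical amination; it sets out from 2 and returns at 16. Double Br/Li exchange of 2 (t-BuLi, 4.2 equiv, THF, −78 °C) gives (2,3,5,6-tetramethoxy-1,4-phenylene)dilithium F5, which is acylated with 3 (2.5 equiv) to 1,1'-(2,3,5,6-tetramethoxy-1,4-phenylene)bis(2-chloroethan-1-one) F6. Amination of F6 with one equivalent of 6 (NaHCO3, DMF, 50 °C), with separation from recovered F6 and the bis-adduct, gives 2-chloro-1-(2,3,5,6-tetramethoxy-4-{[(3-methoxyphenyl)amino]acetyl}phenyl)ethan-1-one F7. Acylation with (CF3CO)2O/pyridine gives N-{2-[4-(chloroacetyl)-2,3,5,6-tetramethoxyphenyl]-2-oxoethyl}-2,2,2-trifluoro-N-(3-methoxyphenyl)acetamide F8, and alkylation of 15 with F8 (NaHCO3, DMF, 50 °C) gives 16.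

3. Step 2. Proton transfer from the acidic CH2Cl group of the amide to the hindered aryllithium may return the debrominated arene in place of carbonyl addition. The fallback separates acylation from halogenation; it sets out from 2 and returns at 8. Aryllithium 4, made as in step 2, is quenched with N-methoxy-N-methylacetamide to give 1-(4-bromo-2,3,5,6-tetramethoxyphenyl)ethan-1-one F9. α-Bromination with PhNMe3Br3 in THF, where the fully substituted ring offers no site for nuclear bromination, gives 2-bromo-1-(4-bromo-2,3,5,6-tetramethoxyphenyl)ethan-1-one F10, which is aminated with 6 (NaHCO3, MeCN, rt) to give 8.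

**Further compounds**

F1 | step 11 | 1-[3-(4-bromo-2,3,5,6-tetramethoxyphenyl)-6-methoxy-1H-indol-1-yl]-2,2,2-trifluoroethan-1-one | COc1ccc2c(-c3c(OC)c(OC)c(Br)c(OC)c3OC)cn(C(=O)C(F)(F)F)c2c1
F2 | step 11 | tert-butyl 5-(benzyloxy)-3-(4,4,5,5-tetramethyl-1,3,2-dioxaborolan-2-yl)-1H-indole-1-carboxylate | CC(C)(C)OC(=O)n1cc(B2OC(C)(C)C(C)(C)O2)c2cc(OCc3ccccc3)ccc21
F3 | step 11 | tert-butyl 5-(benzyloxy)-3-[2,3,5,6-tetramethoxy-4-(6-methoxy-1H-indol-3-yl)phenyl]-1H-indole-1-carboxylate | COc1ccc2c(-c3c(OC)c(OC)c(-c4cn(C(=O)OC(C)(C)C)c5ccc(OCc6ccccc6)cc45)c(OC)c3OC)c[nH]c2c1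
F4 | step 11 | 5-(benzyloxy)-3-[2,3,5,6-tetramethoxy-4-(6-methoxy-1H-indol-3-yl)phenyl]-1H-indole | COc1ccc2c(-c3c(OC)c(OC)c(-c4c[nH]c5ccc(OCc6ccccc6)cc45)c(OC)c3OC)c[nH]c2c1
F5 | step 5 | (2,3,5,6-tetramethoxy-1,4-phenylene)dilithium | [Li]c1c(OC)c(OC)c([Li])c(OC)c1OC
F6 | step 5 | 1,1'-(2,3,5,6-tetramethoxy-1,4-phenylene)bis(2-chloroethan-1-one) | O=C(CCl)c1c(OC)c(OC)c(C(=O)CCl)c(OC)c1OC
F7 | step 5 | 2-chloro-1-(2,3,5,6-tetramethoxy-4-{[(3-methoxyphenyl)amino]acetyl}phenyl)ethan-1-one | COc1cccc(NCC(=O)c2c(OC)c(OC)c(C(=O)CCl)c(OC)c2OC)c1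
F8 | step 5 | N-{2-[4-(chloroacetyl)-2,3,5,6-tetramethoxyphenyl]-2-oxoethyl}-2,2,2-trifluoro-N-(3-methoxyphenyl)acetamide | COc1cccc(N(CC(=O)c2c(OC)c(OC)c(C(=O)CCl)c(OC)c2OC)C(=O)C(F)(F)F)c1
F9 | step 2 | 1-(4-bromo-2,3,5,6-tetramethoxyphenyl)ethan-1-one | CC(=O)c1c(OC)c(OC)c(Br)c(OC)c1OC
F10 | step 2 | 2-bromo-1-(4-bromo-2,3,5,6-tetramethoxyphenyl)ethan-1-one | O=C(CBr)c1c(OC)c(OC)c(Br)c(OC)c1OC
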